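5 questions stand on the table: which flask is best, and what excess of left-handed product over right-handed product each of the 4 flasks ends with.

the same everywhere: left-handed substrate 0.17 M; solid reagent 0.340 M; catalyst 0.34 mM; right-handed substrate 0.17 M; time 5.0 min
- Tuesday's: temperature 50 °C
- Monday's: temperature 35 °C
- Saturday's: temperature 80 °C
- Sunday's: temperature 65 °C

* the best flask by excess of left-handed product over right-handed product; "all alike" if 1.5 percentage points covers them all (Tuesday's / Monday's / Saturday's / Sunday's / all alike)
* excess of left-handed product over right-handed product at the end, Tuesday's
* excess of left-handed product over right-handed product at the end, Monday's
* excess of left-handed product over right-handed product at the end, Saturday's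
* excess of left-handed product over right-handed product at the end, Sunday's

- catalyst is single-handed; left-handed substrate and right-handed substrate are mirror images of each other, charged as a racemate, each of them at the stated concentration
- two of one species on the left: rate k times its square, two consumed each time
- solid reagent is a solid; its amount is given per volume of the solution
- the list of constants is for 35 °C, to be carried to other temperatures by the activation energies
- at the start none of the solid reagent is in solution
- an excess is below zero if the other one leads

Why is there any excess? Partner, fed by the dissolving solid reagent, reacts with a substrate and the catalyst together, and the left-handed substrate reacts with the larger constant, so if the two substrates stayed equal, the excess would be the difference of the two constants over their sum. That is the ceiling set by the selectivity factor, and on Monday's it is 33.3%.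

And what keeps the two substrates equal? Their interconversion, a racemisation with a relaxation half-life of 0.0656 min on Monday's, works against the drain of the favoured form, so this is a dynamic kinetic resolution.

How fast is the drain, when partner is not given? I take partner to climb to about half of its solubility and then fall away, and for the span in which it stands in the flask I put its mean, as an estimate, at a quarter of that solubility. Each substrate then drains at the mean of the two constants times the catalyst times that partner level.

So what do you count? I count turnovers: the relaxation rate, twice the interconversion constant, divided by the drain rate, which on Monday's comes to 4.06. This is the refill number, the racemisation turnovers available for each turnover of the drain.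

Is that enough to reach the ceiling? Not quite. While the drain runs, I take the gap between the substrates to hold where relaxation removes it as fast as the drain opens it, and in this estimate that puts the excess near the ceiling times the refill number over one plus the refill number, so Monday's gets 26.7%.

But heat helps the refill and hurts the ceiling, so which wins, with the partner level kept as I took it for Monday's? Tuesday's has ceiling 26.7% and refill number 8.56, which gives 23.9%. Sunday's has 20.5% and 16.8, which gives 19.4%. Saturday's has 14.7% and 31.1, which gives 14.2%. My choice is therefore Monday's.

The forecast names Monday's too, with 26% there, 23% on Tuesday's, 19% on Sunday's and 14% on Saturday's, and its Monday's figure is lower than mine. Its ground is that “the coolest flask should win even though its slow racemisation costs it the most”.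

    partner + catalyst + left-handed substrate → catalyst + left-handed product (k1 = 4000 L² mol⁻² s⁻¹, Ea1 = 28.0 kJ mol⁻¹)
    partner + catalyst + right-handed substrate → catalyst + right-handed product (k2 = 2000 L² mol⁻² s⁻¹, Ea2 = 36.0 kJ mol⁻¹)
    left-handed substrate ⇌ right-handed substrate (k3 = 0.088 s⁻¹, Ea3 = 72.0 kJ mol⁻¹)
    solid reagent ⇌ partner, rate k4*(cs4 - [partner]) while solid is left; crystals form when [partner] > cs4 (cs4 = 0.17 M, k4 = 0.90 s⁻¹)
    2 partner → homo dimer (k5 = 1.2 L mol⁻¹ s⁻¹, Ea5 = 38.0 kJ mol⁻¹)
    (constants at 35 °C)

The simulation puts Monday's first at 26.9%, with Tuesday's at 23.4%, Sunday's at 19.1% and Saturday's at 14.2%. Monday's still reads 26.9% at 50.0 min. The refill number of 4.06 on Monday's, reckoned with the same partner level, goes inversely with the catalyst, so a neighbour of Monday's charged with 8.5 × 10⁻⁴ M of catalyst is reckoned at a refill number of 1.62, which gives 20.6%, and that neighbour ends at 22.0%.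

The rate constants are made up; the flask was simulated.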